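(Readings and results were generated by integration for substances that don't exist, noise included.)

Beta could not overtake alpha by making target faster, since it was charged with less enzyme. To turn the order, target had to drain out of alpha afterwards, and I asked how large that drain had to be.

the same everywhere: substrate 33 mM
- spring: enzyme 0.56 µM; run made earlier
- autumn: enzyme 2.9 µM; run made earlier
- summer: enzyme 12 µM; run made earlier
- beta: enzyme 3.3 µM; time 6.0 min
- alpha: enzyme 10 µM; time 6.0 min
- gamma: enzyme 2.0 µM; time 6.0 min
- zeta: enzyme 1.5 µM; time 6.0 min
- eta: enzyme 0.80 µM; time 6.0 min

| run | time / min | target / % |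
|---|---|---|
| spring | 0.250 | 3 |
| spring | 0.417 | 2 |
| spring | 0.833 | 7 |
| spring | 1.50 | 12 |
| spring | 3.00 | 9 |
| autumn | 0.250 | 12 |
| autumn | 0.417 | 22 |
| autumn | 0.833 | 29 |
| autumn | 1.50 | 35 |
| autumn | 3.00 | 38 |
| summer | 0.250 | 43 |
| summer | 0.417 | 57 |
| summer | 0.833 | 62 |
| summer | 1.50 | 64 |
| summer | 3.00 | 64 |

(scatter of a reading: 1.5 percentage points)

- percent here means substrate units held: one self-condensation product counts as two
- candidate steps: substrate + enzyme <-> complex; 2 substrate -> self-condensation product; complex <-> enzyme + target

- ranking by amount of target, in percent of the substrate charged, from high to low, at 6.0 min (beta / alpha / gamma / zeta / eta)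
- the same order at 25 min (beta / alpha / gamma / zeta / eta)
- the amount of target, in percent of the substrate charged of the flask you put first, at 6.0 min
- the amount of target, in percent of the substrate charged of the flask you put last, at 6.0 min

Substrate had two ways out: through the enzyme to target, and into self-condensation product. I took the first rate as proportional to enzyme and substrate, and the second to substrate squared. With a fraction s of the substrate left, target then took the share x/(x+s), and summed over the run this gave the plateau Y = x ln(1+1/x). Setting s to 0.5 in the summer run's plateau of 64% gave a first answer, x = 0.889. Put back through x = Y/ln(1+1/x), it became 0.849, and once more 0.822. That value returns 65.4%, against a scatter of 1.5 percentage points. So I carried 0.822 as the split number, a selectivity factor: the enzyme's rate over condensation's at the full charge, scaled with enzyme from the summer run's 12 µM.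

Scaled so, it gave plateaus of 61.7% for alpha, 38.2% for beta and 16.2% for eta. Alpha therefore had to lose 23 points in 19.0 min. At that pace the summer run should have dropped 1.9 points over its last 1.50 min. It read 64% and then 64%, but the difference of two readings carries a scatter of 2.1 points, so this pair could neither show nor exclude such a drain, and my order stayed an estimate.

The forecast gave alpha > beta > gamma > zeta > eta at 6.0 min and alpha > beta > gamma > zeta > eta at 25 min, with 60% for alpha and 14.5% for eta, holding that “the drain is gentle and the ranking should hold at 25 min”.

    substrate + enzyme ⇌ complex (K = 64.0 M⁻¹, k = 85000 M⁻¹ s⁻¹)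
    2 substrate → self-condensation product (k = 0.940 M⁻¹ s⁻¹)
    complex ⇌ enzyme + target (K = 0.760 M, k = 160 s⁻¹)

The flasks gave alpha > beta > gamma > zeta > eta at 6.0 min and alpha > beta > gamma > zeta > eta at 25 min. Alpha, with x = 0.685, gave 61.0% against my 61.7%. Eta, with x = 0.0548, gave 18.2% against my 16.2%. Alpha lost 1.1 points between the two readings, where falling behind beta's 39.5% at 25 min needed 21 points. The split came from condensation: with the step from substrate to self-condensation product taken away, alpha stood at 98.0% instead of 61.0%.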